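**Retrosynthetic overview**
1. Target 9 ⇒ open the pyran ring (ring B) by retro-oxa-6π to ortho-quinone methide 8 ⇒ prenylated bibenzyl resorcylate 6 + prenal 7; C5 of ring A is the only free nuclear position, so the regiochemistry is fixed.
2. 6 ⇒ open ring A by retro-aldol (C2–C7) to the linear tetraketide 5, which already carries the prenyl group on C4.
3. 5 ⇒ Claisen disconnection C6–C7: trianion of the C4-prenylated diketo ester 3 + dihydro-p-coumarate 4 (the starter unit).
4. 3 ⇒ methyl 3,5-dioxohexanoate 1 + prenyl bromide 2.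
5. Ring order: ring C (phenol) is purchased, ring A is formed in step 2, ring B in step 3.

Assumption: the target has no stereocentre and no stereogenic alkene, so it is achiral and no enantiocontrol is needed; compound 1 is taken as a catalogue compound (also one step from dehydroacetic acid with Mg(OMe)2 in MeOH).

**Step 1**
Reactants: 1 methyl 3,5-dioxohexanoate; 2 1-bromo-3-methylbut-2-ene (prenyl bromide)
Product: 3 methyl 4-acetyl-7-methyl-3-oxooct-6-enoate
Conditions: NaH (1.0 equiv), THF, 0 °C, 20 min; then 2 (1.0 equiv), 0 °C → rt, 6 h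
Reagents that add atoms: none
Why: One equivalent of base ionises the most acidic CH2 (C4, between the two ketones, about two pKa units below C2), and C-alkylation of this 1,3-diketone enolate with the soft allylic bromide places the prenyl group on C4 (enolate alkylation; the new C4 centre is racemic and enolisable and is later lost on aromatisation).

**Step 2**
Reactants: 3 methyl 4-acetyl-7-methyl-3-oxooct-6-enoate; 4 methyl 3-(4-hydroxyphenyl)propanoate
Product: 6 methyl 2,4-dihydroxy-6-[2-(4-hydroxyphenyl)ethyl]-3-(3-methylbut-2-en-1-yl)benzoate, via linear triketo ester 5 (not isolated)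
Conditions: 3 (2.1 equiv), LiN(i-Pr)2 (6.5 equiv), THF, −78 → 0 °C; add lithium phenoxide of 4 (4 + 1.0 equiv LiN(i-Pr)2, THF), −78 → 0 °C, 2 h; then AcOH (7.5 equiv), MeOH, 0 °C → rt, 12 h
Reagents that add atoms: none
Why: The trianion of 3 reacts at its last-formed, most basic terminal carbon (C6) with the ester of 4 in a Claisen acylation (Harris-type biomimetic polyketide synthesis), and after partial protonation in amine-buffered methanol the tetraketide closes by intramolecular aldol addition of C2 to the C7 ketone and loses water to give the resorcylate, with the C4 prenyl group ending at C3 between the two hydroxyls.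

**Step 3**
Reactants: 6 methyl 2,4-dihydroxy-6-[2-(4-hydroxyphenyl)ethyl]-3-(3-methylbut-2-en-1-yl)benzoate; 7 3-methylbut-2-enal (prenal)
Product: 9 methyl 7-hydroxy-5-[2-(4-hydroxyphenyl)ethyl]-2,2-dimethyl-8-(3-methylbut-2-en-1-yl)-2H-chromene-6-carboxylate, via ortho-quinone methide 8 (not isolated)
Conditions: 7 (2.0 equiv), ethylenediammonium diacetate (EDDA, 20 mol %), toluene, 110 °C, 12 h
Reagents that add atoms: none
Why: Iminium-catalysed Knoevenagel-type condensation of prenal at C5, the only free position of the resorcylate ring (the monohydric phenol ring does not react under these conditions), gives an ortho-quinone methide that closes onto the adjacent 4-oxygen by oxa-6π electrocyclisation (formal [3+3] chromene annulation), the same ring closure as expected from an oxidised C5-prenyl group.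

**Compound list**
1 | methyl 3,5-dioxohexanoate | COC(=O)CC(=O)CC(C)=O | starting material
2 | 1-bromo-3-methylbut-2-ene (prenyl bromide) | CC(C)=CCBr | starting material
3 | methyl 4-acetyl-7-methyl-3-oxooct-6-enoate (= methyl 4-(3-methylbut-2-en-1-yl)-3,5-dioxohexanoate; racemic at C4, enolised) | COC(=O)CC(=O)C(CC=C(C)C)C(C)=O | intermediate
4 | methyl 3-(4-hydroxyphenyl)propanoate | COC(=O)CCc1ccc(O)cc1 | starting material
5 | methyl 9-(4-hydroxyphenyl)-4-(3-methylbut-2-en-1-yl)-3,5,7-trioxononanoate (linear triketo ester; racemic at C4, enolised) | COC(=O)CC(=O)C(CC=C(C)C)C(=O)CC(=O)CCc1ccc(O)cc1 | intermediate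
6 | methyl 2,4-dihydroxy-6-[2-(4-hydroxyphenyl)ethyl]-3-(3-methylbut-2-en-1-yl)benzoate | COC(=O)c1c(O)c(CC=C(C)C)c(O)cc1CCc1ccc(O)cc1 | intermediate
7 | 3-methylbut-2-enal (prenal) | CC(C)=CC=O | starting material
8 | methyl (3Z)-6-hydroxy-2-[2-(4-hydroxyphenyl)ethyl]-5-(3-methylbut-2-en-1-yl)-3-(3-methylbut-2-en-1-ylidene)-4-oxocyclohexa-1,5-diene-1-carboxylate (ortho-quinone methide) | COC(=O)C1=C(CCc2ccc(O)cc2)/C(=C/C=C(C)C)C(=O)C(CC=C(C)C)=C1O | intermediate
9 | methyl 7-hydroxy-5-[2-(4-hydroxyphenyl)ethyl]-2,2-dimethyl-8-(3-methylbut-2-en-1-yl)-2H-chromene-6-carboxylate (achiral) | COC(=O)c1c(O)c(CC=C(C)C)c2c(c1CCc1ccc(O)cc1)C=CC(C)(C)O2 | target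

**Totals**
Total step count: 3. Longest linear sequence: 3 steps (1 → 3 → 6 → 9).

**Steps most likely to fail, with fallbacks**

Step 2 is the most exposed step. The trianion of a C4-substituted diketo ester must be acylated by an enolisable ester, and the product must close by aldol rather than Claisen or pyrone formation. The fallback inverts the order of chain extension and sets out from 2 and 4, returning at 6. Pentane-2,4-dione is C-alkylated with 2 (K2CO3, acetone, reflux) to 3-(3-methylbut-2-en-1-yl)pentane-2,4-dione F2. Its dianion (LiN(i-Pr)2, THF, 0 °C) is acylated at the terminal methyl by the lithium phenoxide of 4 to give 8-(4-hydroxyphenyl)-3-(3-methylbut-2-en-1-yl)octane-2,4,6-trione F3. The polyanion of F3 (LiN(i-Pr)2, THF, 0 °C; kinetic deprotonation at the methyl terminus) is carboxylated with CO2 to 9-(4-hydroxyphenyl)-4-(3-methylbut-2-en-1-yl)-3,5,7-trioxononanoic acid F4. F4 cyclises at pH 5 (aqueous acetate buffer, rt) to 2,4-dihydroxy-6-[2-(4-hydroxyphenyl)ethyl]-3-(3-methylbut-2-en-1-yl)benzoic acid F5, which is kept cold to avoid decarboxylation. Carboxylate-selective methylation (MeI, KHCO3, DMF, rt) then gives 6.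

Step 1 may give C2-alkylation, O-alkylation or double alkylation of 1. The fallback fixes the regiochemistry by the order of bond formation; it sets out from 2 and returns at 3. The dianion of methyl acetoacetate (LiN(i-Pr)2, 2.1 equiv, THF, 0 °C) is alkylated at its γ-carbon with 2 to give methyl 7-methyl-3-oxooct-6-enoate F1. The dianion of F1 (LiN(i-Pr)2, 2.2 equiv, THF, −78 °C) is then acetylated at the γ-carbon with N-methoxy-N-methylacetamide to give 3.

Step 3 may be slow because C5 is flanked by the hydroxyl and the arylethyl chain. The fallback replaces the condensation by an aryl propargyl ether rearrangement; it sets out from 6 and returns at 9. The most acidic non-chelated hydroxyl of 6 (the 4-OH para to the ester) is alkylated with 3-chloro-3-methylbut-1-yne (K2CO3, 1.1 equiv, KI, CuCl cat., acetone, 50 °C) to give methyl 2-hydroxy-6-[2-(4-hydroxyphenyl)ethyl]-3-(3-methylbut-2-en-1-yl)-4-[(2-methylbut-3-yn-2-yl)oxy]benzoate F6. Heating F6 in xylene at 140 °C triggers Claisen rearrangement to the only free ortho position (C5), a 1,5-hydrogen shift and oxa-6π closure to 9.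

**Further compounds**
F1 | step 1 | methyl 7-methyl-3-oxooct-6-enoate | COC(=O)CC(=O)CCC=C(C)C
F2 | step 2 | 3-(3-methylbut-2-en-1-yl)pentane-2,4-dione | CC(=O)C(CC=C(C)C)C(C)=O
F3 | step 2 | 8-(4-hydroxyphenyl)-3-(3-methylbut-2-en-1-yl)octane-2,4,6-trione | CC(=O)C(CC=C(C)C)C(=O)CC(=O)CCc1ccc(O)cc1
F4 | step 2 | 9-(4-hydroxyphenyl)-4-(3-methylbut-2-en-1-yl)-3,5,7-trioxononanoic acid | OC(=O)CC(=O)C(CC=C(C)C)C(=O)CC(=O)CCc1ccc(O)cc1
F5 | step 2 | 2,4-dihydroxy-6-[2-(4-hydroxyphenyl)ethyl]-3-(3-methylbut-2-en-1-yl)benzoic acid | OC(=O)c1c(O)c(CC=C(C)C)c(O)cc1CCc1ccc(O)cc1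
F6 | step 3 | methyl 2-hydroxy-6-[2-(4-hydroxyphenyl)ethyl]-3-(3-methylbut-2-en-1-yl)-4-[(2-methylbut-3-yn-2-yl)oxy]benzoate | COC(=O)c1c(O)c(CC=C(C)C)c(OC(C)(C)C#C)cc1CCc1ccc(O)cc1
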